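The constants used here are invented; what happens was integrated by code.

5 questions hang on 4 flasks that differ in temperature and in nothing else.

    Qa → Qc (k1 = 0.15 min⁻¹, Ea1 = 101 kJ mol⁻¹)
    Qb + Qc → Qg (k2 = 0.087 M⁻¹ min⁻¹, Ea2 = 78.0 kJ mol⁻¹)
    2 Qc → Qd (k3 = 0.0069 M⁻¹ min⁻¹, Ea3 = 80.0 kJ mol⁻¹)
    Qe ⇌ Qb, rate k4*(csat - [Qb]) (k4 = 0.73 min⁻¹, csat = 200 mM)
    Qc → Qf (k5 = 0.0030 min⁻¹, Ea5 = 104 kJ mol⁻¹)
    (constants at 80 °C)

all flasks: Qa 2.1 M; Qe 200 mM (held); time 3.0 h

| run | temperature |
|---|---|
| dawn | 40 °C |
| summer | 100 °C |
| dusk | 60 °C |
| winter | 80 °C |

- percent here means Qa units held: one Qd counts as two
- a step written with two of one species runs at k times the square of its concentration and takes two of it each time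
- at the start none of Qb is dissolved
- constants are those at 80 °C; use the activation energies for any other temperature

1. which flask leads in amount of Qg, in percent of the Qa charged ("all alike" within 1.5 percentage points) (dawn / summer / dusk / winter / all alike)
2. how much Qg is there at the end, in percent of the Qa charged: dawn
3. how much Qg is there at the end, in percent of the Qa charged: summer
4. how much Qg is there at the end, in percent of the Qa charged: dusk
5. how much Qg is there at the end, in percent of the Qa charged: winter

Climb the ladder in the winter flask, where the constants stand as given. The crossing of Qe into Qb takes 1.37 min, Qa opens to Qc with a half-life of 4.62 min, Qc dimerises at the full charge with a first half-life of 34.5 min, capture by saturated Qb has a time scale of 57.5 min, and the leak to Qf one of 333 min, against a run of 180 min.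

Because the crossing takes less time than capture needs to change Qc, you may write the balance of Qb as steady, inflow equal to use. Even with the whole charge standing as Qc, that balance gives Qb at 80.0% of saturation, which I round up to saturation for this estimate, treating capture as pseudo-first-order.

Because Qa opens sooner than capture acts, the winter flask starts as a burst of Qc, and its fate is a race. With Qb saturated, capture and dimerising consume Qc equally at a Qc fraction of 60.0%. This is the capture constant over twice the dimer constant times the charge, and I call it the crossover fraction. Above it the dimer step is the faster, below it capture.

Add the Qf constant to the numerator and you have the damping fraction, 70.4%. Integrating the race, a Qc fraction f finally yields as Qg the crossover times ln(one plus f over damping). For winter, taking as f the part of the whole charge that capture and the leak alone would consume within 3.0 h, this estimate gives 52.2%.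

My reckoning stops there. In summer the same balance, with the whole charge as Qc, gives Qb at 49.0% of saturation, and at dawn the half-life of Qa, 6.23 h, is longer than the run.

The forecast names winter, with 1.5% at dawn, 40.5% in summer, 28% at dusk and 47.5% in winter, holding for the hot flasks that “the yield is set by competition”. For winter my figure stands above its figure.

The simulation puts winter first, with 1.50% at dawn, 41.3% in summer, 28.7% at dusk and 52.2% in winter. The winter flask ends with 1.42% as Qc, capture then using Qc at 42 times the rate of the dimer step, so it is close to rest but not there. The rule adds 1.2 percentage points to reach 53.4%, and the winter flask left 30.0 h reads 53.4%. The dusk flask ends with 41.6% as Qc and 3.26% as Qa. Its crossover is 62.5% and its damping 68.9%, so the rule, counting both as Qc, adds 31 points to reach 59.7%, and the dusk flask at 30.0 h reads 60.1%.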